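## Retrosynthetic overview

1. The target is reached by global debenzylation of a hexabenzyl ether; the (E)-styryl bond comes from a Horner–Wadsworth–Emmons reaction between a 2,3-diaryl-2,3-dihydrobenzofuran-6-carbaldehyde and a benzyl-protected vanillyl phosphonate.
2. The C3–aryl bond comes from decarboxylative arylation of a trans-2-aryl-2,3-dihydrobenzofuran-3-carboxylic acid with 1,3-bis(benzyloxy)-5-bromobenzene, the aryl entering anti to the C2 aryl group.
3. The dihydrofuran ring is the only ring that is built (all four benzene rings are bought): acid-triggered C2–O closure of a 1,2-diarylpropane-1,3-diol onto one of two equivalent ring A phenols, giving the trans ring.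
4. The key C2–C3 bond comes from an Evans boron syn-aldol between the (S)-4-benzyloxazolidinone imide of a ring A arylacetic acid and 2,4-bis(benzyloxy)benzaldehyde; the configuration is relayed C3 (aldol) → C2 (ring closure) → C3 (arylation).
5. The ring A acid comes from methyl 4-bromo-3,5-dihydroxybenzoate by MOM protection, Suzuki allylation, ozonolysis and Pinnick oxidation.

Assumption: the compounds marked as starting materials and the simple reagents are bought; "not isolated" marks species that are carried on in the same flask.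

## Route

Step 1
Reactants: 1 methyl 4-bromo-3,5-dihydroxybenzoate
Product: 2 methyl 4-bromo-3,5-bis(methoxymethoxy)benzoate
Conditions: MOMCl, i-Pr2NEt, CH2Cl2, 0 °C → rt
Reagents that add atoms: chloromethyl methyl ether, COCCl
Why: Williamson-type O-alkylation masks both phenols as acid-labile methoxymethyl acetals that survive the coupling, oxidation and enolate steps and can later be removed without touching benzyl ethers; no stereocentre is involved.

Step 2
Reactants: 2 methyl 4-bromo-3,5-bis(methoxymethoxy)benzoate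
Product: 3 methyl 3,5-bis(methoxymethoxy)-4-(prop-2-en-1-yl)benzoate
Conditions: allylB(pin), Pd(OAc)2 (5 mol %), SPhos (10 mol %), CsF, THF, 65 °C
Reagents that add atoms: allylboronic acid pinacol ester, C=CCB1OC(C)(C)C(C)(C)O1
Why: Suzuki–Miyaura cross-coupling, in which the para ester activates the C–Br bond and the bulky biaryl phosphine copes with the two ortho substituents, places the allyl group (the future C3 and carboxyl carbons) exactly between the two oxygens; no stereocentre.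

Step 3
Reactants: 3 methyl 3,5-bis(methoxymethoxy)-4-(prop-2-en-1-yl)benzoate
Product: 5 methyl 3,5-bis(methoxymethoxy)-4-(2-oxoethyl)benzoate, via secondary ozonide 4 (not isolated)
Conditions: O3, CH2Cl2, −78 °C; then PPh3, −78 °C → rt
Reagents that add atoms: ozone, [O-][O+]=O
Why: Ozonolysis with reductive work-up cleaves only the terminal alkene (the arene is deactivated by the ester) and gives the arylacetaldehyde, which is used crude; no stereocentre.

Step 4
Reactants: 5 methyl 3,5-bis(methoxymethoxy)-4-(2-oxoethyl)benzoate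
Product: 6 [4-(methoxycarbonyl)-2,6-bis(methoxymethoxy)phenyl]acetic acid
Conditions: NaClO2, NaH2PO4, 2-methyl-2-butene, t-BuOH/H2O, 0 °C → rt
Reagents that add atoms: sodium chlorite, [Na+].[O-]Cl=O
Why: Pinnick oxidation converts the enolisable aldehyde into the acid under buffered, chlorine-scavenged conditions that leave the MOM acetals and the ester intact; no stereocentre.

Step 5
Reactants: 6 [4-(methoxycarbonyl)-2,6-bis(methoxymethoxy)phenyl]acetic acid; 7 (4S)-4-benzyl-1,3-oxazolidin-2-one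
Product: 9 methyl 4-{2-[(4S)-4-benzyl-2-oxo-1,3-oxazolidin-3-yl]-2-oxoethyl}-3,5-bis(methoxymethoxy)benzoate, via mixed pivalic anhydride 8 (not isolated)
Conditions: t-BuCOCl, Et3N, THF, −20 °C; then 7, LiCl, −20 °C → rt
Reagents that add atoms: none
Why: Mixed-anhydride N-acylation of the Evans oxazolidinone (LiCl/Et3N protocol) occurs at the unhindered arylacetyl carbonyl and installs the chiral controller, whose own stereocentre is the only one present.

Step 6
Reactants: 9 methyl 4-{2-[(4S)-4-benzyl-2-oxo-1,3-oxazolidin-3-yl]-2-oxoethyl}-3,5-bis(methoxymethoxy)benzoate; 10 2,4-bis(benzyloxy)benzaldehyde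
Product: 13 (4S)-4-benzyl-3-[(2S,3S)-3-[2,4-bis(benzyloxy)phenyl]-3-hydroxy-2-[4-(methoxycarbonyl)-2,6-bis(methoxymethoxy)phenyl]propanoyl]-1,3-oxazolidin-2-one, via Z-dibutylboron enolate 11 (not isolated), via dibutylboron aldolate 12 (not isolated)
Conditions: n-Bu2BOTf, i-Pr2NEt, CH2Cl2, −78 → 0 °C; then 10, −78 → 0 °C; then MeOH, pH 7 buffer, H2O2, 0 °C
Reagents that add atoms: none
Why: Evans syn-aldol addition, in which soft enolisation gives the Z-boron enolate that adds to the aldehyde through a Zimmerman–Traxler chair on the enolate face away from the auxiliary benzyl group, forms the C2–C3 bond and fixes the aryl-bearing carbon (future C3) as S together with the (S)-carbinol.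

Step 7
Reactants: 13 the syn-aldol imide
Product: 14 methyl 4-[(1S,2R)-1-[2,4-bis(benzyloxy)phenyl]-1,3-dihydroxypropan-2-yl]-3,5-bis(methoxymethoxy)benzoate
Conditions: NaBH4, THF/H2O (4:1), 0 °C → rt
Reagents that add atoms: none
Why: Borohydride reductive cleavage of the activated imide carbonyl is faster than attack on the benzoate ester, so it releases the auxiliary and gives the 1,3-diol without touching either stereocentre (the descriptor at the aryl-bearing carbon changes to R only because the ranking of its substituents changes).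

Step 8
Reactants: 14 methyl 4-[(1S,2R)-1-[2,4-bis(benzyloxy)phenyl]-1,3-dihydroxypropan-2-yl]-3,5-bis(methoxymethoxy)benzoate
Product: 16 methyl (2S,3R)-2-[2,4-bis(benzyloxy)phenyl]-4-hydroxy-3-(hydroxymethyl)-2,3-dihydro-1-benzofuran-6-carboxylate, via tetraol 15 (not isolated)
Conditions: HCl (2 M in MeOH), 0 °C → rt
Reagents that add atoms: none
Why: Acid cleaves both MOM acetals and ionises the benzylic alcohol to a 2,4-dialkoxybenzyl (quinone-methide-like) cation that either of the two equivalent phenols traps in an SN1 five-ring etherification, the aryl group settling trans to the C3 hydroxymethyl group so that C2 becomes S under control of the aldol-derived C3 centre.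

Step 9
Reactants: 16 methyl (2S,3R)-2-[2,4-bis(benzyloxy)phenyl]-4-hydroxy-3-(hydroxymethyl)-2,3-dihydro-1-benzofuran-6-carboxylate
Product: 17 methyl (2S,3R)-4-(benzyloxy)-2-[2,4-bis(benzyloxy)phenyl]-3-(hydroxymethyl)-2,3-dihydro-1-benzofuran-6-carboxylate
Conditions: BnBr, K2CO3, acetone, 56 °C
Reagents that add atoms: benzyl bromide, BrCc1ccccc1
Why: Williamson etherification is chemoselective because carbonate deprotonates only the phenol and not the primary alcohol; the stereocentres are untouched.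

Step 10
Reactants: 17 methyl (2S,3R)-4-(benzyloxy)-2-[2,4-bis(benzyloxy)phenyl]-3-(hydroxymethyl)-2,3-dihydro-1-benzofuran-6-carboxylate
Product: 19 (2S,3S)-4-(benzyloxy)-2-[2,4-bis(benzyloxy)phenyl]-6-(methoxycarbonyl)-2,3-dihydro-1-benzofuran-3-carboxylic acid, via aldehyde 18 (not isolated)
Conditions: TEMPO (20 mol %), PhI(OAc)2, MeCN/H2O (1:1), rt
Reagents that add atoms: water, O
Why: Nitroxyl-catalysed oxidation takes the primary alcohol through the aldehyde hydrate to the acid without strong acid or base, so C2 is untouched and C3 stays in the thermodynamically favoured trans arrangement (descriptor change is nomenclatural).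

Step 11
Reactants: 20 5-bromobenzene-1,3-diol
Product: 21 1,3-bis(benzyloxy)-5-bromobenzene
Conditions: BnBr, K2CO3, DMF, 60 °C
Reagents that add atoms: benzyl bromide, BrCc1ccccc1
Why: Double Williamson etherification of the two phenols gives the protected aryl bromide; no stereocentre.

Step 12
Reactants: 19 (2S,3S)-4-(benzyloxy)-2-[2,4-bis(benzyloxy)phenyl]-6-(methoxycarbonyl)-2,3-dihydro-1-benzofuran-3-carboxylic acid; 21 1,3-bis(benzyloxy)-5-bromobenzene
Product: 22 methyl (2S,3S)-4-(benzyloxy)-2-[2,4-bis(benzyloxy)phenyl]-3-[3,5-bis(benzyloxy)phenyl]-2,3-dihydro-1-benzofuran-6-carboxylate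
Conditions: Ir[dF(CF3)ppy]2(dtbbpy)PF6 (1 mol %), NiCl2(DME) (10 mol %), 4,4′-di-tert-butyl-2,2′-bipyridine (15 mol %), Cs2CO3, DMF, blue LEDs, rt
Reagents that add atoms: none
Why: Photoredox/nickel dual-catalytic decarboxylative arylation oxidises the caesium carboxylate, loss of CO2 gives a planar benzylic C3 radical, and the aryl–nickel species captures it on the face opposite the C2 aryl group, so reductive elimination gives the trans (2S,3S) diaryl product with C3 re-set from the unchanged C2 centre.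

Step 13
Reactants: 22 methyl (2S,3S)-4-(benzyloxy)-2-[2,4-bis(benzyloxy)phenyl]-3-[3,5-bis(benzyloxy)phenyl]-2,3-dihydro-1-benzofuran-6-carboxylate
Product: 23 [(2S,3S)-4-(benzyloxy)-2-[2,4-bis(benzyloxy)phenyl]-3-[3,5-bis(benzyloxy)phenyl]-2,3-dihydro-1-benzofuran-6-yl]methanol
Conditions: i-Bu2AlH, CH2Cl2, −78 → 0 °C; aq. KNaC4H4O6 (potassium sodium tartrate) work-up
Reagents that add atoms: none
Why: Aluminium hydride reduction of the aryl ester gives the benzylic alcohol while the benzyl ethers and both stereocentres are inert.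

Step 14
Reactants: 23 [(2S,3S)-4-(benzyloxy)-2-[2,4-bis(benzyloxy)phenyl]-3-[3,5-bis(benzyloxy)phenyl]-2,3-dihydro-1-benzofuran-6-yl]methanol
Product: 24 (2S,3S)-4-(benzyloxy)-2-[2,4-bis(benzyloxy)phenyl]-3-[3,5-bis(benzyloxy)phenyl]-2,3-dihydro-1-benzofuran-6-carbaldehyde
Conditions: MnO2, CH2Cl2, rt
Reagents that add atoms: none
Why: Heterogeneous MnO2 oxidation is selective for the benzylic alcohol and stops at the aldehyde; no stereocentre is affected.

Step 15
Reactants: 25 [4-(benzyloxy)-3-methoxyphenyl]methanol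
Product: 26 1-(benzyloxy)-4-(chloromethyl)-2-methoxybenzene
Conditions: SOCl2, CH2Cl2, 0 °C → rt
Reagents that add atoms: thionyl chloride, O=S(Cl)Cl
Why: Chlorodehydroxylation of the electron-rich benzylic alcohol through its chlorosulfite gives the benzylic chloride; no stereocentre.

Step 16
Reactants: 26 1-(benzyloxy)-4-(chloromethyl)-2-methoxybenzene
Product: 27 diethyl {[4-(benzyloxy)-3-methoxyphenyl]methyl}phosphonate
Conditions: P(OEt)3, neat, 130 °C
Reagents that add atoms: triethyl phosphite, CCOP(OCC)OCC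
Why: Michaelis–Arbuzov reaction of the reactive benzylic chloride gives the phosphonate with loss of chloroethane; no stereocentre.

Step 17
Reactants: 24 (2S,3S)-4-(benzyloxy)-2-[2,4-bis(benzyloxy)phenyl]-3-[3,5-bis(benzyloxy)phenyl]-2,3-dihydro-1-benzofuran-6-carbaldehyde; 27 diethyl {[4-(benzyloxy)-3-methoxyphenyl]methyl}phosphonate
Product: 28 (2S,3S)-4-(benzyloxy)-6-{(E)-2-[4-(benzyloxy)-3-methoxyphenyl]ethenyl}-2-[2,4-bis(benzyloxy)phenyl]-3-[3,5-bis(benzyloxy)phenyl]-2,3-dihydro-1-benzofuran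
Conditions: KOtBu, THF, 0 °C → rt
Reagents that add atoms: none
Why: Horner–Wadsworth–Emmons olefination of an aromatic aldehyde with a benzylic phosphonate gives the (E)-stilbene through the favoured anti elimination pathway, and the ring stereocentres are not disturbed (any C3 deprotonation would return the more stable trans isomer).

Step 18
Reactants: 28 the hexabenzyl ether
Product: 29 4-[(2S,3S)-3-(3,5-dihydroxyphenyl)-4-hydroxy-6-[(E)-2-(4-hydroxy-3-methoxyphenyl)ethenyl]-2,3-dihydro-1-benzofuran-2-yl]benzene-1,3-diol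
Conditions: BCl3, C6HMe5, CH2Cl2, −78 °C; then MeOH
Reagents that add atoms: none
Why: Lewis-acid debenzylation with BCl3 cleaves the six aryl benzyl ethers at −78 °C while pentamethylbenzene traps the benzyl cations by Friedel–Crafts alkylation, conditions under which the aryl methyl ether, the alkene and the trans (2S,3S) centres are retained.

## Compound list

1 | methyl 4-bromo-3,5-dihydroxybenzoate | COC(=O)c1cc(O)c(Br)c(O)c1 | starting material
2 | methyl 4-bromo-3,5-bis(methoxymethoxy)benzoate | COC(=O)c1cc(OCOC)c(Br)c(OCOC)c1 | intermediate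
3 | methyl 3,5-bis(methoxymethoxy)-4-(prop-2-en-1-yl)benzoate | COC(=O)c1cc(OCOC)c(CC=C)c(OCOC)c1 | intermediate
4 | methyl 3,5-bis(methoxymethoxy)-4-(1,2,4-trioxolan-3-ylmethyl)benzoate (secondary ozonide) | COC(=O)c1cc(OCOC)c(CC2OCOO2)c(OCOC)c1 | intermediate
5 | methyl 3,5-bis(methoxymethoxy)-4-(2-oxoethyl)benzoate | COC(=O)c1cc(OCOC)c(CC=O)c(OCOC)c1 | intermediate
6 | [4-(methoxycarbonyl)-2,6-bis(methoxymethoxy)phenyl]acetic acid | COC(=O)c1cc(OCOC)c(CC(=O)O)c(OCOC)c1 | intermediate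
7 | (4S)-4-benzyl-1,3-oxazolidin-2-one | O=C1N[C@@H](Cc2ccccc2)CO1 | starting material
8 | [4-(methoxycarbonyl)-2,6-bis(methoxymethoxy)phenyl]acetic pivalic anhydride | COC(=O)c1cc(OCOC)c(CC(=O)OC(=O)C(C)(C)C)c(OCOC)c1 | intermediate
9 | methyl 4-{2-[(4S)-4-benzyl-2-oxo-1,3-oxazolidin-3-yl]-2-oxoethyl}-3,5-bis(methoxymethoxy)benzoate | COC(=O)c1cc(OCOC)c(CC(=O)N2[C@@H](Cc3ccccc3)COC2=O)c(OCOC)c1 | intermediate
10 | 2,4-bis(benzyloxy)benzaldehyde | O=Cc1ccc(OCc2ccccc2)cc1OCc1ccccc1 | starting material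
11 | (Z)-O-dibutylboryl enolate of 9 | CCCCB(CCCC)O/C(=C\c1c(OCOC)cc(cc1OCOC)C(=O)OC)N1[C@@H](Cc2ccccc2)COC1=O | intermediate
12 | O-dibutylboryl ether of 13 (boron aldolate) | O=C(N1[C@@H](Cc2ccccc2)COC1=O)[C@@H](c1c(OCOC)cc(cc1OCOC)C(=O)OC)[C@H](OB(CCCC)CCCC)c1ccc(OCc2ccccc2)cc1OCc1ccccc1 | intermediate
13 | (4S)-4-benzyl-3-[(2S,3S)-3-[2,4-bis(benzyloxy)phenyl]-3-hydroxy-2-[4-(methoxycarbonyl)-2,6-bis(methoxymethoxy)phenyl]propanoyl]-1,3-oxazolidin-2-one | O=C(N1[C@@H](Cc2ccccc2)COC1=O)[C@@H](c1c(OCOC)cc(cc1OCOC)C(=O)OC)[C@H](O)c1ccc(OCc2ccccc2)cc1OCc1ccccc1 | intermediate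
14 | methyl 4-[(1S,2R)-1-[2,4-bis(benzyloxy)phenyl]-1,3-dihydroxypropan-2-yl]-3,5-bis(methoxymethoxy)benzoate | OC[C@@H](c1c(OCOC)cc(cc1OCOC)C(=O)OC)[C@H](O)c1ccc(OCc2ccccc2)cc1OCc1ccccc1 | intermediate
15 | methyl 4-[(1S,2R)-1-[2,4-bis(benzyloxy)phenyl]-1,3-dihydroxypropan-2-yl]-3,5-dihydroxybenzoate | OC[C@@H](c1c(O)cc(cc1O)C(=O)OC)[C@H](O)c1ccc(OCc2ccccc2)cc1OCc1ccccc1 | intermediate
16 | methyl (2S,3R)-2-[2,4-bis(benzyloxy)phenyl]-4-hydroxy-3-(hydroxymethyl)-2,3-dihydro-1-benzofuran-6-carboxylate | COC(=O)c1cc(O)c2c(c1)O[C@H](c1ccc(OCc3ccccc3)cc1OCc1ccccc1)[C@H]2CO | intermediate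
17 | methyl (2S,3R)-4-(benzyloxy)-2-[2,4-bis(benzyloxy)phenyl]-3-(hydroxymethyl)-2,3-dihydro-1-benzofuran-6-carboxylate | COC(=O)c1cc(OCc3ccccc3)c2c(c1)O[C@H](c1ccc(OCc3ccccc3)cc1OCc1ccccc1)[C@H]2CO | intermediate
18 | methyl (2S,3S)-4-(benzyloxy)-2-[2,4-bis(benzyloxy)phenyl]-3-formyl-2,3-dihydro-1-benzofuran-6-carboxylate | COC(=O)c1cc(OCc3ccccc3)c2c(c1)O[C@H](c1ccc(OCc3ccccc3)cc1OCc1ccccc1)[C@H]2C=O | intermediate
19 | (2S,3S)-4-(benzyloxy)-2-[2,4-bis(benzyloxy)phenyl]-6-(methoxycarbonyl)-2,3-dihydro-1-benzofuran-3-carboxylic acid | COC(=O)c1cc(OCc3ccccc3)c2c(c1)O[C@H](c1ccc(OCc3ccccc3)cc1OCc1ccccc1)[C@H]2C(=O)O | intermediate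
20 | 5-bromobenzene-1,3-diol | Oc1cc(O)cc(Br)c1 | starting material
21 | 1,3-bis(benzyloxy)-5-bromobenzene | Brc1cc(OCc2ccccc2)cc(OCc2ccccc2)c1 | intermediate
22 | methyl (2S,3S)-4-(benzyloxy)-2-[2,4-bis(benzyloxy)phenyl]-3-[3,5-bis(benzyloxy)phenyl]-2,3-dihydro-1-benzofuran-6-carboxylate | COC(=O)c1cc(OCc3ccccc3)c2c(c1)O[C@H](c1ccc(OCc3ccccc3)cc1OCc1ccccc1)[C@H]2c1cc(OCc2ccccc2)cc(OCc2ccccc2)c1 | intermediate
23 | [(2S,3S)-4-(benzyloxy)-2-[2,4-bis(benzyloxy)phenyl]-3-[3,5-bis(benzyloxy)phenyl]-2,3-dihydro-1-benzofuran-6-yl]methanol | OCc1cc(OCc3ccccc3)c2c(c1)O[C@H](c1ccc(OCc3ccccc3)cc1OCc1ccccc1)[C@H]2c1cc(OCc2ccccc2)cc(OCc2ccccc2)c1 | intermediate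
24 | (2S,3S)-4-(benzyloxy)-2-[2,4-bis(benzyloxy)phenyl]-3-[3,5-bis(benzyloxy)phenyl]-2,3-dihydro-1-benzofuran-6-carbaldehyde | O=Cc1cc(OCc3ccccc3)c2c(c1)O[C@H](c1ccc(OCc3ccccc3)cc1OCc1ccccc1)[C@H]2c1cc(OCc2ccccc2)cc(OCc2ccccc2)c1 | intermediate
25 | [4-(benzyloxy)-3-methoxyphenyl]methanol | COc1cc(CO)ccc1OCc1ccccc1 | starting material
26 | 1-(benzyloxy)-4-(chloromethyl)-2-methoxybenzene | COc1cc(CCl)ccc1OCc1ccccc1 | intermediate
27 | diethyl {[4-(benzyloxy)-3-methoxyphenyl]methyl}phosphonate | CCOP(=O)(OCC)Cc1ccc(OCc2ccccc2)c(OC)c1 | intermediate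
28 | (2S,3S)-4-(benzyloxy)-6-{(E)-2-[4-(benzyloxy)-3-methoxyphenyl]ethenyl}-2-[2,4-bis(benzyloxy)phenyl]-3-[3,5-bis(benzyloxy)phenyl]-2,3-dihydro-1-benzofuran | COc1cc(/C=C/c2cc(OCc3ccccc3)c3c(c2)O[C@H](c2ccc(OCc4ccccc4)cc2OCc2ccccc2)[C@H]3c2cc(OCc3ccccc3)cc(OCc3ccccc3)c2)ccc1OCc1ccccc1 | intermediate
29 | 4-[(2S,3S)-3-(3,5-dihydroxyphenyl)-4-hydroxy-6-[(E)-2-(4-hydroxy-3-methoxyphenyl)ethenyl]-2,3-dihydro-1-benzofuran-2-yl]benzene-1,3-diol | COc1cc(/C=C/c2cc(O)c3c(c2)O[C@H](c2ccc(O)cc2O)[C@H]3c2cc(O)cc(O)c2)ccc1O | target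

## Step count

Total steps: 18. Longest linear sequence: 15 steps (steps 1–10, 12, 13, 14, 17, 18).

## Steps most likely to fail, with fallbacks

**Step 12 (decarboxylative arylation at the hindered benzylic C3).** The stabilised, crowded C3 radical may be captured slowly by nickel, or the electron-rich substrate may be over-oxidised to the benzofuran. The fallback sets out from acid 19 and replaces photochemical oxidation of the free acid by thermal single-electron reduction of a redox-active ester, with an aryl nucleophile in place of the aryl bromide. Acid 19 is condensed with N-hydroxyphthalimide (DIC, DMAP, CH2Cl2) to the N-hydroxyphthalimide ester F1. F1 is cross-coupled under NiCl2(DME)/4,4′-di-tert-butyl-2,2′-bipyridine (THF/DMF, rt) with [3,5-bis(benzyloxy)phenyl]zinc chloride F2, made from bromide 21 with Mg/LiCl and then ZnCl2. The same C3 radical is arylated anti to the C2 aryl group, and the route is rejoined at 22.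

**Step 6 (aldol of a doubly ortho-substituted arylacetyl imide with an electron-rich, ortho-substituted aldehyde).** Slow addition or retro-aldol is possible. The fallback sets out from acid 6 and builds the same C2–C3 bond by Claisen-type C-acylation followed by reduction. Because acylation of the chelated enolate takes the face opposite to that used in the boron aldol, the mirror-image auxiliary is used.
- Acid 6 is coupled, as in step 5 (through anhydride 8), with (4R)-4-benzyl-1,3-oxazolidin-2-one to give the (4R)-imide F3.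
- The sodium enolate of F3 (NaN(SiMe3)2, THF, −78 °C) is acylated with 2,4-bis(benzyloxy)benzoyl chloride F4 (from the commercial acid and oxalyl chloride) anti to the benzyl group, giving the (2S)-β-keto imide F5.
- F5 is kept cold and reduced at once with Zn(BH4)2 (chelation control, −20 °C) to the syn β-hydroxy imide F6.
- NaBH4 in THF/H2O removes the auxiliary and returns the route at diol 14.

**Step 18 (six-fold Lewis-acid debenzylation of the acid-sensitive stilbene–dihydrobenzofuran).** The fallback sets out from aldehyde 24 and moves the Lewis-acid step to before the alkene exists, so that the last step is a mild fluoride deprotection.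
- BCl3/C6HMe5 (CH2Cl2, −78 °C) converts 24 into the pentahydroxy aldehyde F7.
- TBSCl/imidazole (DMF) gives the penta-TBS aldehyde F8.
- Commercial vanillyl alcohol is heated with P(OEt)3 (phosphonylation through the para-quinone methide) to the hydroxy phosphonate F9, which is silylated (TBSCl, imidazole) to the silyl phosphonate F10.
- Horner–Wadsworth–Emmons coupling of F8 with F10 (LiN(SiMe3)2, THF, −78 °C → rt) gives the hexa-TBS stilbene F11.
- Buffered fluoride (TBAF/AcOH, THF, 0 °C) releases the target, rejoining the route at 29.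

## Further compounds

F1 | step 12 | 3-(1,3-dioxoisoindolin-2-yl) 6-methyl (2S,3S)-4-(benzyloxy)-2-[2,4-bis(benzyloxy)phenyl]-2,3-dihydro-1-benzofuran-3,6-dicarboxylate | COC(=O)c1cc(OCc3ccccc3)c2c(c1)O[C@H](c1ccc(OCc3ccccc3)cc1OCc1ccccc1)[C@H]2C(=O)ON1C(=O)c2ccccc2C1=O
F2 | step 12 | [3,5-bis(benzyloxy)phenyl]zinc chloride | Cl[Zn]c1cc(OCc2ccccc2)cc(OCc2ccccc2)c1
F3 | step 6 | methyl 4-{2-[(4R)-4-benzyl-2-oxo-1,3-oxazolidin-3-yl]-2-oxoethyl}-3,5-bis(methoxymethoxy)benzoate | COC(=O)c1cc(OCOC)c(CC(=O)N2[C@H](Cc3ccccc3)COC2=O)c(OCOC)c1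
F4 | step 6 | 2,4-bis(benzyloxy)benzoyl chloride | O=C(Cl)c1ccc(OCc2ccccc2)cc1OCc1ccccc1
F5 | step 6 | (4R)-4-benzyl-3-[(2S)-3-[2,4-bis(benzyloxy)phenyl]-2-[4-(methoxycarbonyl)-2,6-bis(methoxymethoxy)phenyl]-3-oxopropanoyl]-1,3-oxazolidin-2-one | O=C(N1[C@H](Cc2ccccc2)COC1=O)[C@@H](c1c(OCOC)cc(cc1OCOC)C(=O)OC)C(=O)c1ccc(OCc2ccccc2)cc1OCc1ccccc1
F6 | step 6 | (4R)-4-benzyl-3-[(2S,3S)-3-[2,4-bis(benzyloxy)phenyl]-3-hydroxy-2-[4-(methoxycarbonyl)-2,6-bis(methoxymethoxy)phenyl]propanoyl]-1,3-oxazolidin-2-one | O=C(N1[C@H](Cc2ccccc2)COC1=O)[C@@H](c1c(OCOC)cc(cc1OCOC)C(=O)OC)[C@H](O)c1ccc(OCc2ccccc2)cc1OCc1ccccc1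
F7 | step 18 | (2S,3S)-2-(2,4-dihydroxyphenyl)-3-(3,5-dihydroxyphenyl)-4-hydroxy-2,3-dihydro-1-benzofuran-6-carbaldehyde | O=Cc1cc(O)c2c(c1)O[C@H](c1ccc(O)cc1O)[C@H]2c1cc(O)cc(O)c1
F8 | step 18 | (2S,3S)-2-[2,4-bis(tert-butyldimethylsilyloxy)phenyl]-3-[3,5-bis(tert-butyldimethylsilyloxy)phenyl]-4-(tert-butyldimethylsilyloxy)-2,3-dihydro-1-benzofuran-6-carbaldehyde | O=Cc1cc(O[Si](C)(C)C(C)(C)C)c2c(c1)O[C@H](c1ccc(O[Si](C)(C)C(C)(C)C)cc1O[Si](C)(C)C(C)(C)C)[C@H]2c1cc(O[Si](C)(C)C(C)(C)C)cc(O[Si](C)(C)C(C)(C)C)c1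
F9 | step 18 | diethyl [(4-hydroxy-3-methoxyphenyl)methyl]phosphonate | CCOP(=O)(OCC)Cc1ccc(O)c(OC)c1
F10 | step 18 | diethyl {[4-(tert-butyldimethylsilyloxy)-3-methoxyphenyl]methyl}phosphonate | CCOP(=O)(OCC)Cc1ccc(O[Si](C)(C)C(C)(C)C)c(OC)c1
F11 | step 18 | (2S,3S)-2-[2,4-bis(tert-butyldimethylsilyloxy)phenyl]-3-[3,5-bis(tert-butyldimethylsilyloxy)phenyl]-4-(tert-butyldimethylsilyloxy)-6-{(E)-2-[4-(tert-butyldimethylsilyloxy)-3-methoxyphenyl]ethenyl}-2,3-dihydro-1-benzofuran | COc1cc(/C=C/c2cc(O[Si](C)(C)C(C)(C)C)c3c(c2)O[C@H](c2ccc(O[Si](C)(C)C(C)(C)C)cc2O[Si](C)(C)C(C)(C)C)[C@H]3c2cc(O[Si](C)(C)C(C)(C)C)cc(O[Si](C)(C)C(C)(C)C)c2)ccc1O[Si](C)(C)C(C)(C)C
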